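The runs stem from a simulated flask with made-up constants, and the scatter is random.

Intermediate A in the alpha flask has to be carried from 80.0 s to 6.0 min, so I wanted a number from which time drops out.

| flask | starting material | partner | remark | time |
|---|---|---|---|---|
| alpha | 20 mM | 12 mM | the very flask that is asked about, followed so far |  |
| gamma | 20 mM | 6 mM | run made earlier |  |
| flask | 20 mM | 12.0 mM |  | 6.0 min |

alpha run (percent of the starting material charged)

| time / s | side product / % | target / % | intermediate B / % | intermediate A / % | starting material / % |
|---|---|---|---|---|---|
| 10.0 | 0.9 | 5.8 | 22.5 | 2.4 | 69.5 |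
| 15.0 | 0 | 11.1 | 25.0 | 4.6 | 61.4 |
| 25.0 | 0 | 11.6 | 26.7 | 4.8 | 54.5 |
| 40.0 | 0 | 11.9 | 28.7 | 6.4 | 50.1 |
| 80.0 | 1.8 | 11.4 | 27.7 | 12.0 | 44.1 |

gamma run (percent of the starting material charged)

| time / min | side product / % | target / % | intermediate B / % | intermediate A / % | starting material / % |
|---|---|---|---|---|---|
| 0.167 | 0 | 4.0 | 11.3 | 2.5 | 81.6 |
| 0.500 | 0 | 5.2 | 15.3 | 8.1 | 68.2 |
| 0.833 | 1.1 | 7.7 | 16.8 | 12.4 | 64.7 |
| 1.33 | 3.1 | 7.4 | 16.3 | 17.8 | 57.5 |
| 2.00 | 3.4 | 8.3 | 15.5 | 25.0 | 50.9 |
| 2.50 | 3.5 | 7.6 | 14.6 | 26.3 | 46.0 |

(readings scatter by 1 percentage point)

* the species in which most of what was charged as starting material, at 6.0 min sits (side product / starting material / intermediate A / target / intermediate B)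
* the largest share itself, whichever of these holds it, in percent of the starting material charged

- percent here means starting material units held: one side product counts as two
- steps under discussion: 2 partner -> homo dimer; starting material <-> intermediate A; intermediate B <-> target; starting material + partner <-> intermediate B; starting material + intermediate A -> side product

Starting material feeds intermediate A by a first-order step, and starting material plus intermediate A makes side product. Divide one rate by the other, with the way back of the first step left out of my reckoning, and starting material, partner and time drop out. The last gamma reading gives 0.506 for the leak, side product share over the square of intermediate A share, a selectivity factor of a kind, though its side product reading of 3.5% carries a scatter of 1 percentage point. Used over made, for intermediate A, is the leak times its share.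

In gamma, intermediate A grew by 0.189 min⁻¹ of the starting material present. At 80.0 s the alpha flask held a pool of starting material, intermediate B and target of 83.2%, 53.0% of it free starting material. I held that split, so the pool drains at 0.100 min⁻¹ and reaches 52.1% at 6.0 min. By this reckoning intermediate A crosses starting material near 4.30 min. At 6.0 min I reckoned 39.9% intermediate A, ahead of 27.6% starting material, with 8.06% side product. The curve is bending but has no level yet: made over used is still 4.95.

The forecast also chose intermediate A, at 34%, lower than my figure, and it read the growth of that intermediate with “little reverse reaction visible”.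

The flask gave intermediate A at 38.9%, with starting material at 24.7% and side product at 9.71%.

    2 partner → homo dimer (k = 0.510 M⁻¹ s⁻¹)
    starting material ⇌ intermediate A (K = 18.0, k = 0.00330 s⁻¹)
    intermediate B ⇌ target (K = 0.450, k = 0.120 s⁻¹)
    starting material + partner ⇌ intermediate B (K = 220 M⁻¹, k = 4.80 M⁻¹ s⁻¹)
    starting material + intermediate A → side product (k = 0.0860 M⁻¹ s⁻¹)

At 6.00 min the flask made intermediate A 4.50 times faster than it used it up, each step taken net, and the leak with the flask's own share puts that ratio at 5.08. The neighbour charged with 30 mM partner held 29.6% intermediate A, for which the leak gives 4.43% side product, and that neighbour held 5.34%.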